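- The candidate steps conserve the sum of the catalyst forms, and each turn of the cycle spends one reagent and makes one target, so I looked for the rate at which reagent is spent.

| setting | north | south-west | beta | delta | gamma | eta |
|---|---|---|---|---|---|---|
| substrate | 20 mM | 20 mM | 20 mM | 20 mM | 20 mM | 20 mM |
| reagent | 0.46 equiv | 4.2 equiv | 0.400 equiv | 0.800 equiv | 1.50 equiv | 3.00 equiv |
| free catalyst | 0.75 mol% | 0.75 mol% | 0.75 mol% | 0.75 mol% | 0.75 mol% | 0.75 mol% |
| remark | run made earlier | run made earlier |  |  |  |  |
| time |  |  | 8.0 h | 8.0 h | 8.0 h | 8.0 h |

| run | time / h | target / % |
|---|---|---|
| north | 1.33 | 3 |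
| north | 3.00 | 3 |
| north | 4.00 | 5 |
| north | 6.00 | 10 |
| south-west | 1.33 | 18 |
| south-west | 3.00 | 44 |
| south-west | 4.00 | 59 |
| south-west | 6.00 | 75 |

(each reading ± 1.5 percentage points)

- the numbers in the tables scatter with a standard deviation of 1.5 percentage points
- candidate steps: substrate + free catalyst -> catalyst intermediate A; reagent + catalyst intermediate A <-> catalyst intermediate B; catalyst intermediate B -> by-product + catalyst intermediate C; catalyst intermediate C -> free catalyst + target; target + free catalyst <-> isomer of the product + free catalyst
- "hardly changes" means that all values lie within two and a half points (for a concentration: within two and a half percent of the largest)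

- amount of target at the end, in percent of the substrate charged for beta, delta, gamma, eta, in this order
- how that number moves from the first to the last of them (rises, then falls / rises all the way / falls all the way / hardly changes / falls, then rises)

- From the south-west run between 1.33 h and 4.00 h I read the spending rate κ, the share of its own charge that reagent loses per hour, as 0.0366 h⁻¹.
- The last north reading gave 0.0362 h⁻¹, about the same at a charge 9.13 times smaller, so I treated the rate as pseudo-first-order in reagent: κ times c_reagent.
- The start rate, in shares of the substrate per hour, was then 0.0146 h⁻¹ for beta and 0.110 h⁻¹ for eta.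
- The first slowing I reckoned with was reagent spent. By 8.0 h my reckoning multiplied the rate by 0.746, and since I read κ as independent of the charge, I gave beta, delta, gamma and eta this same factor.
- Averaged over the run, the slowing was 0.867, which gave 10.1%, 20.3%, 38.0% and 76.1%.
- A second slowing came late. The same reckoning for the south-west run gave 57.1% at 4.00 h against a reading of 59%, but 82.7% at 6.00 h against 75%, a gap of 7.7 percentage points.
- My number for gamma stayed below that south-west reading of 59%, so I kept my numbers for beta, delta and gamma. My number for eta lay above it, so I placed eta between 68.4% and 76.1%, and my row rose from first to last.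
- The forecast gave 12%, 24%, 42% and 68%, rises all the way, higher than mine for beta, delta and gamma, holding that “the rate is nearly proportional to reagent”.
- The flasks gave 10.2%, 20.4%, 37.8% and 72.8%: rises all the way.

    substrate + free catalyst → catalyst intermediate A (k = 2.90 × 10⁵ L mol⁻¹ h⁻¹)
    reagent + catalyst intermediate A ⇌ catalyst intermediate B (K = 8.50 L mol⁻¹, k = 250 L mol⁻¹ h⁻¹)
    catalyst intermediate B → by-product + catalyst intermediate C (k = 2500 h⁻¹)
    catalyst intermediate C → free catalyst + target (k = 5700 h⁻¹)
    target + free catalyst ⇌ isomer of the product + free catalyst, rate k5*[free catalyst]*[target] forward; the back reaction follows from the equilibrium constant (K = 1.90, k = 15000 L mol⁻¹ h⁻¹)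

- At 8.00 h eta held 74.6% of its reagent charge, where my factor stood at 74.6%. Carried to beta at 80.0 h, κ left 5.35% of the reagent charge, and beta held 5.16%.

The runs were generated by integration from invented constants, noise included.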